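**Strategy.** The trans-fused γ-lactone cannot readily be closed at O–C6 on a finished chair cyclohexane, so both rings are closed together. The all-equatorial C6(O)–C7(C)–C8(O) triad of the cyclohexane/γ-lactone pair is read as anti addition of an aldehyde carbon (C8) and a carboxyl oxygen across an (E)-C6=C7 alkene. One Lewis acid step on the acyclic keto aldehyde 13 forms C7–C8 and O–C6, two rings and three stereocentres, with unambiguous 6,12-lactone regiochemistry. The C5/C10 tertiary–quaternary pair of 13 comes from an enantioselective boron Ireland–Claisen rearrangement of a trans-β-hydromuconate allyl ester. The hydroxyisopropenyl group travels as an acetyl group.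

Key step: step 8

Numbering (elemanolide):
- The ring is C5–C10.
- C10 carries the C14 methyl and the C1=C2 vinyl group.
- C5 carries C4(=C3)C15.
- C6 carries the lactone oxygen, C7 carries C11, C8 carries the acyloxy group, and C9 is CH2.
- The lactone is O–C12(=O)–C11(=C13).
- α is the face of the C6 and C8 oxygens; β is the face of the C10 methyl.
- TBS = tert-butyldimethylsilyl.

Assumption: the (R,R)-diazaborolidine controller is taken to deliver the (5R,6S)-acid 9. The sense of induction is assigned by analogy; if it proves opposite, the (S,S)-controller is used.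

Step 1
Reactants: 1 tert-butyl(but-3-yn-1-yloxy)dimethylsilane
Product: 4 (E)-5-(TBS-oxy)-3-methylpent-2-en-1-ol, via alkenyl dimethylalane 2 (not isolated), via lithium alanate 3 (not isolated)
Conditions: Me3Al, Cp2ZrCl2 (cat.), CH2Cl2, 0 °C → rt; n-BuLi, THF, −78 °C; (CH2O)n, rt; aq. work-up
Reagents that add atoms: trimethylaluminium C[Al](C)C; formaldehyde (as paraformaldehyde) C=O
Why: Negishi Zr-catalysed syn-carboalumination places CH3 and Al cis on the terminal alkyne, and the alanate traps formaldehyde with retention, which fixes the (E)-trisubstituted alkene.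

Step 2
Reactants: 4 (E)-5-(TBS-oxy)-3-methylpent-2-en-1-ol; 5 (E)-hex-3-enedioic acid (trans-β-hydromuconic acid, 3 equiv)
Product: 6 (E)-hex-3-enedioic acid mono[(E)-5-(TBS-oxy)-3-methylpent-2-enyl] ester
Conditions: DIC, DMAP (cat.), THF, 0 °C
Reagents that add atoms: none
Why: In this Steglich esterification the excess of the cheap symmetrical diacid should make the mono-ester the main product, and low temperature with catalytic DMAP should avoid migration of the β,γ-double bond.

Step 3
Reactants: 6 half ester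
Product: 7 1-tert-butyl 6-[(E)-5-(TBS-oxy)-3-methylpent-2-enyl] (E)-hex-3-enedioate
Conditions: Cl3CC(=NH)Ot-Bu, cyclohexane/CH2Cl2, rt
Reagents that add atoms: tert-butyl 2,2,2-trichloroacetimidate CC(C)(C)OC(=N)C(Cl)(Cl)Cl
Why: tert-Butyl transfer from the trichloroacetimidate is promoted by the acid itself and needs no base, so the skipped alkene and the silyl ether should be untouched.

Step 4
Reactants: 7 mixed diester
Product: 9 tert-butyl (3E,5R,6S)-5-carboxy-6-methyl-6-vinyl-8-(TBS-oxy)oct-3-enoate, via boron ketene acetal 8 (not isolated)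
Conditions: (R,R)-bis-sulfonamide, BBr3, CH2Cl2 (controller formed in situ, volatiles removed); 7, i-Pr2NEt, CH2Cl2, −78 °C, then −20 °C; aq. work-up
Reagents that add atoms: none
Why: In this enantioselective boron-mediated Ireland–Claisen rearrangement, soft enolisation with i-Pr2NEt in CH2Cl2 should give the Z(O)-ketene acetal of the less hindered allyl ester, and a chair [3,3] shift onto the (E)-allyl terminus sets the C5/C10 tertiary–quaternary pair, the relative configuration coming from the two alkene geometries and the absolute one from the chiral diazaborolidine.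

Step 5
Reactants: 9 Claisen acid
Product: 11 tert-butyl (3E,5R,6S)-5-acetyl-6-methyl-6-vinyl-8-(TBS-oxy)oct-3-enoate, via acid chloride 10 (not isolated)
Conditions: 1-chloro-N,N,2-trimethylprop-1-en-1-amine, CH2Cl2, 0 °C; Me2CuLi (MeLi, CuI), Et2O, −78 °C
Reagents that add atoms: lithium dimethylcuprate [Li+].C[Cu-]C
Why: Neutral acid chloride formation (Ghosez reagent) and Gilman cuprate acylation should stop at the ketone and spare the tert-butyl ester and the C5 stereocentre.

Step 6
Reactants: 11 silyl ether ketone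
Product: 12 tert-butyl (3E,5R,6S)-5-acetyl-8-hydroxy-6-methyl-6-vinyloct-3-enoate
Conditions: HF·pyridine, THF, 0 °C
Reagents that add atoms: none
Why: Fluoride-mediated silyl ether cleavage under mildly acidic conditions should avoid base-induced conjugation of the β,γ-unsaturated ketone.

Step 7
Reactants: 12 primary alcohol
Product: 13 tert-butyl (3E,5R,6S)-5-acetyl-6-methyl-8-oxo-6-vinyloct-3-enoate
Conditions: Dess–Martin periodinane, CH2Cl2, 0 °C → rt
Reagents that add atoms: none
Why: Dess–Martin oxidation is neutral and stops at the aldehyde, so the 1,5-keto aldehyde should survive without aldol closure and is used directly.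

Step 8
Reactants: 13 keto aldehyde
Product: 15 hydroxy keto lactone (5β-acetyl; 6α-O/7β-CH2 trans-fused γ-lactone; 8α-OH; 10β-methyl; 10α-vinyl), via dioxocarbenium ion 14 (not isolated)
Conditions: SnCl4 (3 equiv), 2,6-di-tert-butylpyridine, CH2Cl2 (dilute), −78 → −30 °C; aq. work-up
Reagents that add atoms: none
Why: Proposed new method: SnCl4 activates the C8 aldehyde, C7 of the (E)-C6=C7 alkene attacks it through a chair transition state, and the carbonyl oxygen of the tert-butyl ester adds to C6 anti to the new C7–C8 bond as positive charge develops, giving dioxocarbenium ion 14, which loses isobutene to leave lactone 15. The closest known reaction types are Prins bicyclisations of (E)-alkenes carrying a tethered O-nucleophile, Lewis acid aldehyde–alkene carbocyclisations and carboxyl-terminated polyene cyclisations, all of which turn an (E)-alkene into a trans ring fusion; new here is their combination in a carbocycle-forming closure onto an unactivated 1,2-disubstituted alkene. The cyclohexane closes exo at the carbonyl and endo at the alkene (6-endo-trig), and the γ-lactone closes by O–C6 bond formation, 5-endo with respect to the alkene as in the halolactonisation of β,γ-unsaturated acids. C6 and C7 follow from anti addition to the (E)-alkene (O and CH2 trans-diequatorial), the alkene face is chosen by C5 and C10 (acetyl and vinyl equatorial, methyl axial in the chair), and C8–O becomes equatorial because an axial O–Sn group would clash with the axial C10 methyl. Chemoselectivity rests on masking the nucleophilic isopropenyl group as an acetyl group, on the vinyl group reaching C8 only through four- or five-membered modes, and on the fact that only the 6-endo cation at C6 can be captured as a γ-lactone. Because the carboxyl oxygen is delivered to C6 while C8 keeps the aldehyde oxygen, the 6,12-lactone should form without the 8,12-isomer that acyl closure of a 6,8-diol would allow.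

Step 9
Reactants: 15 hydroxy keto lactone
Product: 16 8α-hydroxy-13-norelema-1,3-dien-12,6α-olide (5αH,6βH,7αH,10β-methyl)
Conditions: Zn, CH2Br2, TiCl4, THF/CH2Cl2, 0 °C → rt
Reagents that add atoms: dibromomethane BrCBr
Why: Takai–Lombardo methylenation is non-basic and ketone-selective, so the β-acyloxy ketone should not eliminate and the lactone should be kept.

Step 10
Reactants: 17 methyl (R)-3-hydroxy-2-methylpropanoate ((R)-Roche ester)
Product: 18 methyl (R)-3-(TBS-oxy)-2-methylpropanoate
Conditions: TBSCl, imidazole, DMF, rt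
Reagents that add atoms: tert-butyldimethylsilyl chloride CC(C)(C)[Si](C)(C)Cl
Why: Standard imidazole-promoted silylation of a primary alcohol leaves the α-stereocentre untouched.

Step 11
Reactants: 18 silylated Roche ester
Product: 19 (R)-3-(TBS-oxy)-2-methylpropanoic acid
Conditions: LiOH, THF/H2O, 0 °C → rt; then 1 M HCl
Reagents that add atoms: lithium hydroxide [Li+].[OH-]
Why: Mild saponification of the unhindered methyl ester should proceed without epimerisation or loss of the primary silyl ether.

Step 12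
Reactants: 16 hydroxy lactone; 19 (R)-3-(TBS-oxy)-2-methylpropanoic acid
Product: 20 8α-[(R)-3-(TBS-oxy)-2-methylpropanoyloxy]-13-norelema-1,3-dien-12,6α-olide
Conditions: DIC, DMAP, CH2Cl2, 0 °C → rt
Reagents that add atoms: none
Why: Steglich esterification of the only free, equatorial hydroxyl group brings in the side-chain stereocentre from the chiral pool.

Step 13
Reactants: 20 acylated lactone
Product: 23 8α-[(R)-3-(TBS-oxy)-2-methylpropanoyloxy]elema-1,3,11(13)-trien-12,6α-olide, via Mannich base 21 (not isolated), via methiodide 22 (not isolated)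
Conditions: LiHMDS (1.05 equiv), THF, −78 °C; CH2=NMe2+ I−; MeI, THF, rt; aq. NaHCO3
Reagents that add atoms: N,N-dimethylmethyleneiminium iodide (Eschenmoser's salt) C=[N+](C)C.[I-]
Why: Kinetic enolisation of the more acidic and less hindered lactone CH2, followed by an Eschenmoser Mannich reaction, quaternisation and Hofmann-type elimination, should install the exocyclic methylene without creating a lasting stereocentre.

Step 14
Reactants: 23 α-methylene lactone
Product: 24 15-hydroxy-8α-[(R)-3-(TBS-oxy)-2-methylpropanoyloxy]elema-1,3,11(13)-trien-12,6α-olide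
Conditions: SeO2 (cat.), t-BuOOH, CH2Cl2, 0 °C → rt
Reagents that add atoms: selenium dioxide (oxygen carrier) O=[Se]=O; tert-butyl hydroperoxide (terminal oxygen source) CC(C)(C)OO
Why: Catalytic SeO2/t-BuOOH allylic hydroxylation (ene reaction, then [2,3]-shift) should occur at the isopropenyl group, the only electron-rich alkene with allylic C–H, and should prefer its CH3 over the tertiary C5–H.

Step 15
Reactants: 24 silyl ether
Product: 25 target CNP0133858.1
Conditions: HF·pyridine, THF, 0 °C → rt
Reagents that add atoms: none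
Why: Buffered fluoride desilylation frees the primary side-chain alcohol without touching the α-methylene lactone or the ester.

**Compound list**

1 | tert-butyl(but-3-yn-1-yloxy)dimethylsilane | C#CCCO[Si](C)(C)C(C)(C)C | starting material
2 | [(E)-4-(TBS-oxy)-2-methylbut-1-enyl]dimethylalane | C[Al](C)/C=C(\C)CCO[Si](C)(C)C(C)(C)C | intermediate
3 | lithium n-butyl alanate of 2 | [Li+].CCCC[Al-](C)(C)/C=C(\C)CCO[Si](C)(C)C(C)(C)C | intermediate
4 | (E)-5-(TBS-oxy)-3-methylpent-2-en-1-ol | OC/C=C(\C)CCO[Si](C)(C)C(C)(C)C | intermediate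
5 | (E)-hex-3-enedioic acid | OC(=O)C/C=C/CC(=O)O | starting material
6 | (E)-hex-3-enedioic acid mono[(E)-5-(TBS-oxy)-3-methylpent-2-enyl] ester | OC(=O)C/C=C/CC(=O)OC/C=C(\C)CCO[Si](C)(C)C(C)(C)C | intermediate
7 | 1-tert-butyl 6-[(E)-5-(TBS-oxy)-3-methylpent-2-enyl] (E)-hex-3-enedioate | CC(C)(C)OC(=O)C/C=C/CC(=O)OC/C=C(\C)CCO[Si](C)(C)C(C)(C)C | intermediate
8 | Z(O)-boron ketene acetal of 7 carrying the (R,R)-diazaborolidine | CC(C)(C)OC(=O)C/C=C/C=C(\OB1N(S(=O)(=O)c2cc(C(F)(F)F)cc(C(F)(F)F)c2)[C@H](c2ccccc2)[C@H](N1S(=O)(=O)c1cc(C(F)(F)F)cc(C(F)(F)F)c1)c1ccccc1)OC/C=C(\C)CCO[Si](C)(C)C(C)(C)C | intermediate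
9 | tert-butyl (3E,5R,6S)-5-carboxy-6-methyl-6-vinyl-8-(TBS-oxy)oct-3-enoate | C=C[C@](C)(CCO[Si](C)(C)C(C)(C)C)[C@H](C(=O)O)/C=C/CC(=O)OC(C)(C)C | intermediate
10 | acid chloride of 9 | C=C[C@](C)(CCO[Si](C)(C)C(C)(C)C)[C@H](C(=O)Cl)/C=C/CC(=O)OC(C)(C)C | intermediate
11 | tert-butyl (3E,5R,6S)-5-acetyl-6-methyl-6-vinyl-8-(TBS-oxy)oct-3-enoate | C=C[C@](C)(CCO[Si](C)(C)C(C)(C)C)[C@H](C(C)=O)/C=C/CC(=O)OC(C)(C)C | intermediate
12 | tert-butyl (3E,5R,6S)-5-acetyl-8-hydroxy-6-methyl-6-vinyloct-3-enoate | C=C[C@](C)(CCO)[C@H](C(C)=O)/C=C/CC(=O)OC(C)(C)C | intermediate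
13 | tert-butyl (3E,5R,6S)-5-acetyl-6-methyl-8-oxo-6-vinyloct-3-enoate | C=C[C@](C)(CC=O)[C@H](C(C)=O)/C=C/CC(=O)OC(C)(C)C | intermediate
14 | bicyclic tert-butoxy dioxocarbenium ion, C8 oxygen bound as tetrachlorostannate (zwitterion) | C=C[C@]1(C)C[C@H](O[Sn-](Cl)(Cl)(Cl)Cl)[C@H]2CC(OC(C)(C)C)=[O+][C@@H]2[C@H]1C(C)=O | intermediate
15 | hydroxy keto lactone (5β-acetyl, 6α-O/7β-CH2 trans-γ-lactone, 8α-OH, 10β-methyl, 10α-vinyl) | C=C[C@]1(C)C[C@H](O)[C@H]2CC(=O)O[C@@H]2[C@H]1C(C)=O | intermediate
16 | 8α-hydroxy-13-norelema-1,3-dien-12,6α-olide | C=C[C@]1(C)C[C@H](O)[C@H]2CC(=O)O[C@@H]2[C@H]1C(C)=C | intermediate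
17 | methyl (R)-3-hydroxy-2-methylpropanoate | COC(=O)[C@H](C)CO | starting material
18 | methyl (R)-3-(TBS-oxy)-2-methylpropanoate | COC(=O)[C@H](C)CO[Si](C)(C)C(C)(C)C | intermediate
19 | (R)-3-(TBS-oxy)-2-methylpropanoic acid | OC(=O)[C@H](C)CO[Si](C)(C)C(C)(C)C | intermediate
20 | 8α-[(R)-3-(TBS-oxy)-2-methylpropanoyloxy]-13-norelema-1,3-dien-12,6α-olide | C=C[C@]1(C)C[C@H](OC(=O)[C@H](C)CO[Si](C)(C)C(C)(C)C)[C@H]2CC(=O)O[C@@H]2[C@H]1C(C)=C | intermediate
21 | 11-(dimethylaminomethyl) lactone (C11 epimers) | C=C[C@]1(C)C[C@H](OC(=O)[C@H](C)CO[Si](C)(C)C(C)(C)C)[C@H]2C(CN(C)C)C(=O)O[C@@H]2[C@H]1C(C)=C | intermediate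
22 | methiodide of 21 (C11 epimers) | C=C[C@]1(C)C[C@H](OC(=O)[C@H](C)CO[Si](C)(C)C(C)(C)C)[C@H]2C(C[N+](C)(C)C)C(=O)O[C@@H]2[C@H]1C(C)=C.[I-] | intermediate
23 | 8α-[(R)-3-(TBS-oxy)-2-methylpropanoyloxy]elema-1,3,11(13)-trien-12,6α-olide | C=C[C@]1(C)C[C@H](OC(=O)[C@H](C)CO[Si](C)(C)C(C)(C)C)[C@H]2C(=C)C(=O)O[C@@H]2[C@H]1C(C)=C | intermediate
24 | 15-hydroxy-8α-[(R)-3-(TBS-oxy)-2-methylpropanoyloxy]elema-1,3,11(13)-trien-12,6α-olide | C=C[C@]1(C)C[C@H](OC(=O)[C@H](C)CO[Si](C)(C)C(C)(C)C)[C@H]2C(=C)C(=O)O[C@@H]2[C@H]1C(=C)CO | intermediate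
25 | (3aR,4S,6S,7R,7aR)-7-(3-hydroxyprop-1-en-2-yl)-6-methyl-3-methylidene-2-oxo-6-vinyloctahydrobenzofuran-4-yl (2R)-3-hydroxy-2-methylpropanoate | C=C[C@]1(C)C[C@H](OC(=O)[C@H](C)CO)[C@H]2C(=C)C(=O)O[C@@H]2[C@H]1C(=C)CO | target

Total step count: 15. Longest linear sequence: 13 steps (steps 1–9 and 12–15).

**Steps most likely to fail**

**1. Step 8 (Proposed new method).**
- What may go wrong:
  - the alkene is flanked by two acceptor-bearing carbons and may be too weak a nucleophile;
  - the acidic C5 proton may be lost, or a 1,2-hydride shift may occur, before the ester captures C6;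
  - the keto aldehyde may undergo aldol closure.
- The fallback uses known chemistry, with a radical instead of a cationic ring closure. It sets out from 11 and comes back at 20.
- Takai–Lombardo methylenation of 11 gives the triene ester F1.
- Shi epoxidation (D-fructose-derived ketone, Oxone, buffered) of its only trans-disubstituted alkene gives the (6R,7R)-epoxide F2.
- DBU opens the β,γ-epoxy ester by E1cB to the γ-hydroxy (E)-enoate F3, which fixes the 6α-oxygen.
- TBSOTf/2,6-lutidine gives the bis-silyl ether F4, and CSA in MeOH then frees the primary alcohol F5.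
- Dess–Martin oxidation gives the aldehyde F6.
- SmI2/t-BuOH closes C7–C8 by a 6-exo-trig ketyl–enoate cyclisation to the all-equatorial cyclohexanol F7.
- Steglich esterification of its free 8α-OH with 19 gives the ester F8.
- HF·pyridine followed by PPTS in warm benzene removes both silyl groups and closes the 6,12-lactone at the acyl carbon, giving the hydroxy ester lactone F9.
- TBSCl/imidazole returns to 20.

**2. Step 4.**
- What may go wrong:
  - competing soft enolisation at the tert-butyl ester terminus;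
  - erosion of ketene acetal geometry for the dienolate;
  - slow rearrangement onto the trisubstituted allyl terminus, with loss of diastereo- or enantioselectivity.
- The fallback sets out from 7 and comes back at 9.
- LDA (2.3 equiv) and TMSCl in THF/DMPU enolise both ester termini on purpose. Only the allyl terminus can undergo the classical Ireland–Claisen shift.
- Aqueous work-up restores the tert-butyl β,γ-unsaturated ester and gives the racemic acid F10.
- Crystallisation with 1-phenylethylamine (one enantiomer, chosen to precipitate the required acid) gives the diastereomerically pure ammonium salt F11, and acidification returns 9.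

**3. Step 13.**
- What may go wrong:
  - enolisation of the side-chain ester, followed by β-elimination of silanolate;
  - O-to-C acyl transfer onto the lactone enolate.
- The fallback sets out from 16 and comes back at 23. It carries out the methylenation before any second ester is present.
- TESOTf/2,6-lutidine gives the triethylsilyl ether F12.
- LDA, Eschenmoser's salt, MeI and aq. NaHCO3 give the α-methylene lactone silyl ether F13.
- HF·pyridine gives the 8α-hydroxy α-methylene lactone F14.
- Steglich esterification with 19 returns to 23.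

**Further compounds**

F1 | step 8 | tert-butyl (3E,5S,6S)-6-methyl-5-(prop-1-en-2-yl)-6-vinyl-8-(TBS-oxy)oct-3-enoate (same spatial arrangement as 11) | C=C[C@](C)(CCO[Si](C)(C)C(C)(C)C)[C@H](C(C)=C)/C=C/CC(=O)OC(C)(C)C
F2 | step 8 | (6R,7R)-trans-epoxide of F1 (elemanolide C6/C7) | C=C[C@](C)(CCO[Si](C)(C)C(C)(C)C)[C@H](C(C)=C)[C@H]1O[C@@H]1CC(=O)OC(C)(C)C
F3 | step 8 | γ-hydroxy (E)-enoate (6-OH as in the target) | C=C[C@](C)(CCO[Si](C)(C)C(C)(C)C)[C@H](C(C)=C)[C@@H](O)/C=C/C(=O)OC(C)(C)C
F4 | step 8 | bis-TBS ether of F3 | C=C[C@](C)(CCO[Si](C)(C)C(C)(C)C)[C@H](C(C)=C)[C@@H](O[Si](C)(C)C(C)(C)C)/C=C/C(=O)OC(C)(C)C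
F5 | step 8 | primary alcohol from F4 | C=C[C@](C)(CCO)[C@H](C(C)=C)[C@@H](O[Si](C)(C)C(C)(C)C)/C=C/C(=O)OC(C)(C)C
F6 | step 8 | aldehyde from F5 | C=C[C@](C)(CC=O)[C@H](C(C)=C)[C@@H](O[Si](C)(C)C(C)(C)C)/C=C/C(=O)OC(C)(C)C
F7 | step 8 | all-equatorial cyclohexanol (6α-OTBS, 7β-CH2CO2t-Bu, 8α-OH) | C=C[C@]1(C)C[C@H](O)[C@@H](CC(=O)OC(C)(C)C)[C@H](O[Si](C)(C)C(C)(C)C)[C@H]1C(C)=C
F8 | step 8 | 8-O-[(R)-3-(TBS-oxy)-2-methylpropanoyl] ester of F7 | C=C[C@]1(C)C[C@H](OC(=O)[C@H](C)CO[Si](C)(C)C(C)(C)C)[C@@H](CC(=O)OC(C)(C)C)[C@H](O[Si](C)(C)C(C)(C)C)[C@H]1C(C)=C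
F9 | step 8 | 8α-[(R)-3-hydroxy-2-methylpropanoyloxy]-13-norelema-1,3-dien-12,6α-olide | C=C[C@]1(C)C[C@H](OC(=O)[C@H](C)CO)[C@H]2CC(=O)O[C@@H]2[C@H]1C(C)=C
F10 | step 4 | racemic 9 (both enantiomers) | C=C[C@](C)(CCO[Si](C)(C)C(C)(C)C)[C@H](C(=O)O)/C=C/CC(=O)OC(C)(C)C.C=C[C@@](C)(CCO[Si](C)(C)C(C)(C)C)[C@@H](C(=O)O)/C=C/CC(=O)OC(C)(C)C
F11 | step 4 | 1-phenylethylammonium salt of 9 (hand of the amine not drawn) | C=C[C@](C)(CCO[Si](C)(C)C(C)(C)C)[C@H](C(=O)[O-])/C=C/CC(=O)OC(C)(C)C.CC([NH3+])c1ccccc1
F12 | step 13 | 8-O-triethylsilyl ether of 16 | C=C[C@]1(C)C[C@H](O[Si](CC)(CC)CC)[C@H]2CC(=O)O[C@@H]2[C@H]1C(C)=C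
F13 | step 13 | 8α-(triethylsilyloxy)elema-1,3,11(13)-trien-12,6α-olide | C=C[C@]1(C)C[C@H](O[Si](CC)(CC)CC)[C@H]2C(=C)C(=O)O[C@@H]2[C@H]1C(C)=C
F14 | step 13 | 8α-hydroxyelema-1,3,11(13)-trien-12,6α-olide | C=C[C@]1(C)C[C@H](O)[C@H]2C(=C)C(=O)O[C@@H]2[C@H]1C(C)=C
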